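I decided to keep the flask's books on Z, the limiting reagent, with the smallest charge, and to ask what each entry held when G stopped growing.

| setting | Wednesday's | Sunday's | Thursday's | flask |
|---|---|---|---|---|
| Z | 0.091 M | 0.091 M | 0.18 M | 0.091 M |
| L | 0.273 M | 0.273 M | 0.273 M | 0.273 M |
| Q | 0.137 M | 0.137 M | 0.137 M | 0.137 M |
| J | 0.091 M | 0.14 M | 0.182 M | 0.182 M |
| remark | run made earlier | run made earlier | run made earlier |  |
| time |  |  |  | 3.0 h |

- Wednesday's (time / h: G / %, E / %): 0.333: 48.4, 0; 0.500: 62.6, 0.8; 0.833: 72.0, 2.0; 1.33: 78.5, 4.6; 2.00: 78.9, 4.1; 4.00: 72.0, 13.7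
- Sunday's (time / h: G / %, E / %): 0.333: 49.2, 1.0; 0.500: 60.7, 0.3; 0.833: 72.8, 1.3; 1.33: 77.8, 5.3; 2.00: 73.3, 8.9; 4.00: 63.5, 17.6
- Thursday's (time / h: G / %, E / %): 0.333: 39.1, 2.0; 0.500: 48.4, 2.3; 1.00: 57.0, 3.6; 2.00: 52.3, 10.0; 4.00: 45.1, 14.8

(standard deviation of a reading: 1 percentage point)



1. the best time, 3.0 h at the latest, for G
2. the amount of G, in percent of the Z charged, at that time

The first entry is G plus E. In Wednesday's and Sunday's runs, which share the flask's Z, L and Q, it averaged 83.1 % at 1.33 h and 83.4 % at 4.00 h, so I booked it as flat from 1.33 h, with the remaining 16.9 % unread.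

The second entry splits that sum. Between the last two readings G fell at 0.0458 h⁻¹ on Wednesday and 0.0718 h⁻¹ on Sunday, a ratio of 1.57 against 1.54 in c_J. The flask's c_J is twice the Z charged, so I held it constant and scaled Sunday's reading to 0.0933 h⁻¹. This is the toll, the pseudo-first-order constant for the share of G passing to E each hour. Counting G as present from the first reading at 0.333 h, I booked 7.38 % as E by 1.33 h, which left 75.7 % as G.

The forecast said 75.5 % at 1.25 h, beside my 75.7 % at 1.33 h, holding that “J does speed the loss of G”.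

The flask gave 75.0 % of G at 1.23 h, within the forecast's margins, and at that time it also held 15.7 % as D and 2.26 % as X. Running the toll from that moment to 3.0 h brings G to 63.6 %, whereas the flask stood at 65.7 %, a gap of 2.2 percentage points beside that X.

    Z + L → X (k = 0.340 M⁻¹ min⁻¹)
    J + G → E (k = 0.00910 M⁻¹ min⁻¹)
    Q + X → G (k = 1.10 M⁻¹ min⁻¹)
    Z + Q → D (k = 0.140 M⁻¹ min⁻¹)

With 0.55 M of Q and c_J unchanged, the toll run from 0.333 h to 3.0 h gave me E over G of 0.283. The computed end of that flask holds 41.2 % as G, 13.0 % as E and 45.8 % as D, an E over G of 0.316.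

(The readings were generated by integration for an exercise; the scatter is artificial.)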